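**Retrosynthetic overview**
1. GA55 ⇐ Δ1-3-ketone (3-dehydro-GA3 ester): 1β-OH by conjugate borylation/oxidation, 3β-OH by bulky-hydride reduction; ring A ⇐ lactone-enolate/Z-enal aldol (C-3–C-4).
2. γ-Lactone (C-4–C-5) ⇐ intramolecular Michael addition of a C-10 propanoate onto a Δ5-7-ester; C-10 carbinol ⇐ acetylide addition to a C-10 ketone.
3. B/C/D enone ester ⇐ C-6 ketone (enol triflate carbonylation, γ-oxidation); ring D ⇐ new nickel-catalysed cyclisation of an angular allyl group onto the C-13 ketone.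
4. cis-Hydrindanedione ⇐ Birch reduction of 6-methoxy-1-indanone, then palladium-catalysed decarboxylative asymmetric allylation (C-8, the only source of absolute configuration).
5. Ring order: B and C (bought as the indanone, ring C dearomatised) → D → γ-lactone → A.

Assumption: 1, 2, 14 and 15 are catalogue chemicals; from compound 9 on, atoms carry gibberellane numbers (C-1 to C-19 as in GA55), β is the face of H-5, H-9, C-7 and the C-15/C-16 bridge, α the face of the lactone bridge and C-14; TES = SiEt3, TMSE = CH2CH2SiMe3.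

**Step 1**
Reactants: 1 6-methoxy-1-indanone; 2 allyl chloroformate
Product: 4 allyl 5-methoxy-2,6-dihydro-1H-inden-3-yl carbonate, via potassium dienolate 3 (not isolated)
Conditions: K (2.2 equiv), t-BuOH (1.0 equiv), NH3(l)/THF, −78 °C; NH3 evaporated; 2 (2.5 equiv), THF, −78 → 0 °C
Reagents that add atoms: none
Why: Birch reduction of the aryl ketone with one equivalent of proton donor protonates the ring para to the carbonyl (C-12) and stops at the cross-conjugated potassium dienolate, which is acylated on oxygen by the chloroformate (Birch reduction with enolate O-acylation); no stereocentre is formed.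

**Step 2**
Reactants: 4 allyl 5-methoxy-2,6-dihydro-1H-inden-3-yl carbonate
Product: 5 (S)-7a-allyl-6-methoxy-2,3,5,7a-tetrahydro-1H-inden-1-one
Conditions: Pd2(dba)3 (2.5 mol %; dba = dibenzylideneacetone), (S)-t-Bu-PHOX (6 mol %), THF, 25 °C
Reagents that add atoms: none
Why: Decarboxylative asymmetric allylic alkylation (Tsuji–Trost type): zerovalent palladium ionises the allyl carbonate, CO2 is lost and the allyl-palladium enolate recombines at the fully substituted α-carbon inside the chiral PHOX pocket, setting the C-8 quaternary centre as (S) (ligand sense assigned by analogy with tetralone-type enol carbonates; the antipodal ligand is used if it proves opposite).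

**Step 3**
Reactants: 5 (S)-7a-allyl-6-methoxy-2,3,5,7a-tetrahydro-1H-inden-1-one
Product: 7 (3aR,7aS)-7a-allyl-3,3a,7,7a-tetrahydro-1H-indene-1,6(2H)-dione, via β,γ-enone 6 (not isolated)
Conditions: 3 M HCl, THF, 23 → 40 °C
Reagents that add atoms: water, O
Why: Acid hydrolysis of the methyl enol ether unmasks the C-13 ketone and the β,γ-double bond then moves into conjugation through the dienol (the usual Birch work-up isomerisation), the reversible protonation at C-9 giving the thermodynamically preferred cis-fused hydrindenone (H-9 syn to the angular allyl group).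

**Step 4**
Reactants: 7 (3aR,7aS)-7a-allyl-3,3a,7,7a-tetrahydro-1H-indene-1,6(2H)-dione
Product: 8 (3aS,7aS)-7a-allylhexahydro-1H-indene-1,6(2H)-dione
Conditions: [(Ph3P)CuH]6 (0.4 equiv), H2O (5 equiv), THF, 23 °C
Reagents that add atoms: none
Why: Stryker-type conjugate reduction: the copper hydride adds 1,4 to the enone only, leaving the isolated ketone and the terminal alkene, and water protonates the copper enolate; no new stereocentre (3aR to 3aS is a priority change only).

**Step 5**
Reactants: 8 (3aS,7aS)-7a-allylhexahydro-1H-indene-1,6(2H)-dione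
Product: 9 9-methylene-8-(triethylsilyloxy)tricyclo[6.2.1.0^{1,5}]undecan-2-one (B/C/D ketone: C-6 ketone; 13-OTES; 16-ene; H-9β)
Conditions: Ni(cod)2 (20 mol %; cod = 1,5-cyclooctadiene), PCy2Ph (40 mol %), Et3SiOTf (1.5 equiv), 2,6-lutidine (3 equiv), toluene, 40 °C; AcOH/H2O/THF work-up
Reagents that add atoms: triethylsilyl trifluoromethanesulfonate, CC[Si](CC)(CC)OS(=O)(=O)C(F)(F)F
Why: Proposed new method: an intramolecular nickel-catalysed ketone–alkene coupling in which the silyl triflate activates the C-13 ketone, zerovalent nickel undergoes oxidative cyclisation with the angular allyl group so that the internal alkene carbon C-16 bonds to C-13 (five-membered ring D; bonding through C-17 would give a bicyclo[2.2.2]octane, and the hindered C-6 ketone could only close a four-membered ring), β-hydride elimination of H-16 from the oxanickelacycle restores the C-16/C-17 double bond as the exocyclic methylene and lutidine removes HOTf to return the catalyst, the bridge geometry fixing the C-13 configuration; the closest known reaction type is the intermolecular nickel-catalysed three-component coupling of terminal alkenes, aldehydes and silyl triflates to 2-substituted allylic silyl ethers, extended here to a ketone and to bridged-ring formation.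

**Step 6**
Reactants: 9 B/C/D ketone
Product: 11 enol triflate (6-trifluoromethanesulfonyloxy-Δ5 derivative of 9), via potassium enolate 10 (not isolated)
Conditions: KN(SiMe3)2, THF, −78 °C; PhNTf2, −78 → 0 °C
Reagents that add atoms: N-phenylbis(trifluoromethanesulfonimide), O=S(=O)(N(c1ccccc1)S(=O)(=O)C(F)(F)F)C(F)(F)F
Why: The ketone can enolise only towards C-5 because C-8 is quaternary, so the potassium enolate is trapped regiospecifically as the enol triflate.

**Step 7**
Reactants: 11 enol triflate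
Product: 12 TMSE enoate (2-(trimethylsilyl)ethyl Δ5-7-oate; C-10 is CH2; 13-OTES; 16-ene)
Conditions: Pd(OAc)2 (5 mol %), PPh3 (10 mol %), CO (1 atm), Et3N, Me3SiCH2CH2OH (5 equiv), DMF, 50 °C
Reagents that add atoms: carbon monoxide, [C-]#[O+]; 2-(trimethylsilyl)ethanol, C[Si](C)(C)CCO
Why: Palladium-catalysed alkoxycarbonylation of the enol triflate (oxidative addition, CO insertion, alcoholysis) installs C-7 as a fluoride-labile ester.

**Step 8**
Reactants: 12 TMSE enoate
Product: 13 enone ester (10-oxo derivative of 12)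
Conditions: Rh2(cap)4 (1 mol %; cap = caprolactamate), t-BuOOH (70 % aq., 8 equiv), K2CO3, CH2Cl2, 23 °C
Reagents that add atoms: tert-butyl hydroperoxide, CC(C)(C)OO
Why: Allylic oxidation by the tert-butylperoxyl radical: the ring C-10 hydrogen γ to the ester is abstracted (the radical is delocalised into the enoate) and the mixed peroxide collapses to the ketone, as in the known conversion of cycloalkene carboxylates into their 3-oxo derivatives.

**Step 9**
Reactants: 13 enone ester; 14 3,3-diethoxyprop-1-yne; 15 propanoic anhydride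
Product: 17 propanoate (10β-(3,3-diethoxyprop-1-ynyl)-10α-propanoyloxy derivative of 12), via lithium alkoxide 16 (not isolated)
Conditions: 14, n-BuLi, THF, −78 °C; 13, −78 °C; 15, −78 → 0 °C
Reagents that add atoms: none
Why: 1,2-Addition of the lithium acetylide to the C-10 ketone from the β face (anti to C-11 on the neighbouring C-9) sets C-10 with the oxygen α, and the lithium alkoxide is acylated in the same flask.

**Step 10**
Reactants: 17 propanoate
Product: 20 alkynyl γ-lactone (19,10α-lactone; H-5β; 6β-CO2TMSE; 10β-(3,3-diethoxyprop-1-ynyl); C-4 epimers), via propanoate enolate 18 (not isolated), via ester enolate 19 (not isolated)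
Conditions: KN(SiMe3)2 (1.1 equiv), THF, −78 → −20 °C; t-BuOH, 23 °C; AcOH
Reagents that add atoms: none
Why: Intramolecular 5-exo-trig Michael addition of the propanoate enolate to C-5 of the unsaturated ester; the tether on the α-oxygen forces the C-4–C-5 bond onto the α face (cis-fused γ-lactone, H-5β), and the KOt-Bu/t-BuOH present after the first quench equilibrates C-6 to the trans arrangement (C-7 β), while C-4 stays an inconsequential epimer mixture.

**Step 11**
Reactants: 20 alkynyl γ-lactone
Product: 21 (Z)-alkenyl lactone (10β-[(Z)-3,3-diethoxyprop-1-enyl])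
Conditions: H2 (1 atm), Pd/CaCO3 poisoned with Pb(OAc)2, quinoline, EtOAc, 23 °C
Reagents that add atoms: none
Why: Lindlar semihydrogenation stops at the Z-alkene and spares the 1,1-disubstituted alkene; the Z geometry brings C-3 within reach of C-4.

**Step 12**
Reactants: 21 (Z)-alkenyl lactone
Product: 22 (Z)-enal lactone (10β-[(Z)-3-oxoprop-1-enyl])
Conditions: 10 % aq. oxalic acid on SiO2, CH2Cl2, 23 °C
Reagents that add atoms: water, O
Why: Mild heterogeneous acetal hydrolysis gives the Z-enal without Z/E isomerisation and leaves the tertiary silyl ether, lactone and ester intact.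

**Step 13**
Reactants: 22 (Z)-enal lactone
Product: 24 13-O-TES-gibberellic acid (GA3) TMSE ester together with its 3-epimer, via lactone enolate 23 (not isolated)
Conditions: KOt-Bu (1.0 equiv), THF/t-BuOH, −20 °C; AcOH
Reagents that add atoms: none
Why: Intramolecular aldol addition of the lactone enolate to the non-enolisable Z-enal closes ring A; the C-3–C-4 bond can form only on the face of C-4 that carries the C-10–C-1 bridge, which fixes the C-4 quaternary centre (methyl β), and both C-3 epimers are carried on.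

**Step 14**
Reactants: 24 13-O-TES-GA3 TMSE ester (both C-3 epimers)
Product: 25 13-O-TES-3-dehydro-GA3 TMSE ester (Δ1-3-ketone)
Conditions: MnO2 (20 equiv), CH2Cl2, 23 °C
Reagents that add atoms: none
Why: Allylic alcohol oxidation with MnO2 converts both C-3 epimers into the same enone.

**Step 15**
Reactants: 25 Δ1-3-ketone
Product: 27 1β-hydroxy-3-ketone (13-O-TES-3-dehydro-GA55 TMSE ester), via boronate 26 (not isolated)
Conditions: B2pin2 (1.2 equiv), CuCl (5 mol %), Xantphos (5 mol %), NaOt-Bu (10 mol %), MeOH (2 equiv), THF, 23 °C; then NaBO3·4H2O, THF/H2O, 0 → 23 °C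
Reagents that add atoms: sodium perborate, [Na+].[O-]OB=O (the C-1 oxygen); bis(pinacolato)diboron, CC1(C)OB(OC1(C)C)B1OC(C)(C)C(C)(C)O1 (boron of 26, lost again on oxidation)
Why: Copper-catalysed conjugate borylation: the boryl-copper adds to C-1 from the exposed β face (the α face is covered by the lactone bridge) and perborate oxidation with retention gives the 1β-alcohol.

**Step 16**
Reactants: 27 1β-hydroxy-3-ketone
Product: 28 13-O-TES-GA55 TMSE ester
Conditions: LiBH(s-Bu)3 (2.2 equiv), THF, −78 °C; AcOH, MeOH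
Reagents that add atoms: none
Why: Bulky-hydride reduction: axial approach on the β face is blocked by the axial 1β-alkoxide and H-5, so hydride enters from the α side (equatorial attack) and gives the axial 3β-alcohol, the syn-1,3-diol.

**Step 17**
Reactants: 28 13-O-TES-GA55 TMSE ester
Product: 29 GA55 (1β,3β,13-trihydroxy-19,10-lactone 7-acid)
Conditions: Bu4NF (6 equiv), AcOH (6 equiv), THF, 23 → 40 °C; aq. citric acid work-up
Reagents that add atoms: none
Why: Fluoride cleaves the tertiary silyl ether and fragments the 2-(trimethylsilyl)ethyl ester (loss of ethene) in one operation, the acetic acid buffer suppressing retro-aldol epimerisation at C-3.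

**Compound list**
1 | 6-methoxy-1-indanone | COc1ccc2CCC(=O)c2c1 | starting material
2 | allyl chloroformate | C=CCOC(Cl)=O | starting material
3 | potassium 5-methoxy-2,6-dihydro-1H-inden-3-olate (Birch dienolate) | [K+].[O-]C1=C2C=C(OC)CC=C2CC1 | intermediate
4 | allyl 5-methoxy-2,6-dihydro-1H-inden-3-yl carbonate | C=CCOC(=O)OC1=C2C=C(OC)CC=C2CC1 | intermediate
5 | (S)-7a-allyl-6-methoxy-2,3,5,7a-tetrahydro-1H-inden-1-one | C=CC[C@]12C=C(OC)CC=C1CCC2=O | intermediate
6 | (S)-7a-allyl-2,3,7,7a-tetrahydro-1H-indene-1,6(5H)-dione | C=CC[C@]12CC(=O)CC=C1CCC2=O | intermediate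
7 | (3aR,7aS)-7a-allyl-3,3a,7,7a-tetrahydro-1H-indene-1,6(2H)-dione (cis-fused) | C=CC[C@]12CC(=O)C=C[C@H]1CCC2=O | intermediate
8 | (3aS,7aS)-7a-allylhexahydro-1H-indene-1,6(2H)-dione (cis-fused) | C=CC[C@]12CC(=O)CC[C@H]1CCC2=O | intermediate
9 | 9-methylene-8-(triethylsilyloxy)tricyclo[6.2.1.0^{1,5}]undecan-2-one (C-6 ketone; 13-OTES; 16-ene; H-9β) | C=C1C[C@]23C[C@@]1(O[Si](CC)(CC)CC)CC[C@H]2CCC3=O | intermediate
10 | potassium C-5/C-6 enolate of 9 | C=C1C[C@]23C[C@@]1(O[Si](CC)(CC)CC)CC[C@H]2CC=C3O[K] | intermediate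
11 | enol triflate of 9 (6-OTf, Δ5) | C=C1C[C@]23C[C@@]1(O[Si](CC)(CC)CC)CC[C@H]2CC=C3OS(=O)(=O)C(F)(F)F | intermediate
12 | TMSE enoate (Δ5-7-oate; 13-OTES; 16-ene) | C=C1C[C@]23C[C@@]1(O[Si](CC)(CC)CC)CC[C@H]2CC=C3C(=O)OCC[Si](C)(C)C | intermediate
13 | enone ester (10-oxo-Δ5-7-oate) | C=C1C[C@]23C[C@@]1(O[Si](CC)(CC)CC)CC[C@H]2C(=O)C=C3C(=O)OCC[Si](C)(C)C | intermediate
14 | 3,3-diethoxyprop-1-yne | C#CC(OCC)OCC | starting material
15 | propanoic anhydride | CCC(=O)OC(=O)CC | starting material
16 | lithium 10α-alkoxide (10β-(3,3-diethoxyprop-1-ynyl)) | C=C1C[C@]23C[C@@]1(O[Si](CC)(CC)CC)CC[C@H]2[C@](O[Li])(C#CC(OCC)OCC)C=C3C(=O)OCC[Si](C)(C)C | intermediate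
17 | 10α-propanoate of the 10β-(3,3-diethoxyprop-1-ynyl) carbinol | C=C1C[C@]23C[C@@]1(O[Si](CC)(CC)CC)CC[C@H]2[C@](OC(=O)CC)(C#CC(OCC)OCC)C=C3C(=O)OCC[Si](C)(C)C | intermediate
18 | potassium enolate of propanoate 17 | C=C1C[C@]23C[C@@]1(O[Si](CC)(CC)CC)CC[C@H]2[C@](OC(O[K])=CC)(C#CC(OCC)OCC)C=C3C(=O)OCC[Si](C)(C)C | intermediate
19 | potassium C-6 ester enolate of the cyclised lactone | C=C1C[C@]23C[C@@]1(O[Si](CC)(CC)CC)CC[C@H]2[C@@]1(C#CC(OCC)OCC)OC(=O)C(C)[C@H]1C3=C(O[K])OCC[Si](C)(C)C | intermediate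
20 | alkynyl γ-lactone (H-5β; C-7 β; C-4 epimers) | C=C1C[C@]23C[C@@]1(O[Si](CC)(CC)CC)CC[C@H]2[C@@]1(C#CC(OCC)OCC)OC(=O)C(C)[C@H]1[C@@H]3C(=O)OCC[Si](C)(C)C | intermediate
21 | (Z)-alkenyl lactone (C-4 epimers) | C=C1C[C@]23C[C@@]1(O[Si](CC)(CC)CC)CC[C@H]2[C@@]1(/C=C\C(OCC)OCC)OC(=O)C(C)[C@H]1[C@@H]3C(=O)OCC[Si](C)(C)C | intermediate
22 | (Z)-enal lactone (C-4 epimers) | C=C1C[C@]23C[C@@]1(O[Si](CC)(CC)CC)CC[C@H]2[C@@]1(/C=C\C=O)OC(=O)C(C)[C@H]1[C@@H]3C(=O)OCC[Si](C)(C)C | intermediate
23 | potassium lactone enolate of 22 | C=C1C[C@]23C[C@@]1(O[Si](CC)(CC)CC)CC[C@H]2[C@@]1(/C=C\C=O)OC(O[K])=C(C)[C@H]1[C@@H]3C(=O)OCC[Si](C)(C)C | intermediate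
24 | 13-O-TES-GA3 TMSE ester and its 3-epimer (C-3 unspecified) | C=C1C[C@]23C[C@@]1(O[Si](CC)(CC)CC)CC[C@H]2[C@@]12OC(=O)[C@@](C)([C@H]1[C@@H]3C(=O)OCC[Si](C)(C)C)C(O)C=C2 | intermediate
25 | 13-O-TES-3-dehydro-GA3 TMSE ester (Δ1-3-ketone) | C=C1C[C@]23C[C@@]1(O[Si](CC)(CC)CC)CC[C@H]2[C@@]12OC(=O)[C@@](C)([C@H]1[C@@H]3C(=O)OCC[Si](C)(C)C)C(=O)C=C2 | intermediate
26 | 1β-pinacolboryl-3-ketone | C=C1C[C@]23C[C@@]1(O[Si](CC)(CC)CC)CC[C@H]2[C@@]12OC(=O)[C@@](C)([C@H]1[C@@H]3C(=O)OCC[Si](C)(C)C)C(=O)C[C@H]2B4OC(C)(C)C(C)(C)O4 | intermediate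
27 | 1β-hydroxy-3-ketone (13-O-TES-3-dehydro-GA55 TMSE ester) | C=C1C[C@]23C[C@@]1(O[Si](CC)(CC)CC)CC[C@H]2[C@@]12OC(=O)[C@@](C)([C@H]1[C@@H]3C(=O)OCC[Si](C)(C)C)C(=O)C[C@H]2O | intermediate
28 | 13-O-TES-GA55 TMSE ester | C=C1C[C@]23C[C@@]1(O[Si](CC)(CC)CC)CC[C@H]2[C@@]12OC(=O)[C@@](C)([C@H]1[C@@H]3C(=O)OCC[Si](C)(C)C)[C@@H](O)C[C@H]2O | intermediate
29 | GA55 | C=C1C[C@]23C[C@@]1(O)CC[C@H]2[C@@]12OC(=O)[C@@](C)([C@H]1[C@@H]3C(=O)O)[C@@H](O)C[C@H]2O | target

**Totals and risks**
Total step count: 17. Longest linear sequence: 17 steps (1 → 29).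

Most likely to fail, first: step 2 (enantioselective allylation of an untested, acid-sensitive cross-conjugated enol carbonate; yield and ee uncertain). The fallback sets out from 1 and comes back at 5: classical Birch reductive C-alkylation (K, NH3, t-BuOH; LiBr; allyl bromide) gives racemic 7a-allyl-6-methoxy-2,3,5,7a-tetrahydro-1H-inden-1-one F1 in one step, and preparative chromatography on a chiral stationary phase delivers 5.

Second: step 5 (the proposed nickel cyclisation; silyl-triflate enolisation of the ketones, the homoallylic ene-type pathway or alkene isomerisation could compete). The fallback uses known chemistry, sets out from 8 and comes back at 9: Lemieux–Johnson cleavage (OsO4 cat., NaIO4, 2,6-lutidine, dioxane/H2O) gives the keto aldehyde (3aS,7aS)-7a-(2-oxoethyl)hexahydro-1H-indene-1,6(2H)-dione F2; the Ohira–Bestmann reagent (dimethyl (1-diazo-2-oxopropyl)phosphonate, K2CO3, MeOH) gives the propargyl diketone F3; SmI2/HMPA/t-BuOH in THF effects the ketyl–alkyne 5-exo-dig cyclisation to the bridgehead allylic alcohol F4 (any over-reduced C-6 carbinol is re-oxidised with Dess–Martin periodinane); Et3SiOTf/2,6-lutidine then gives 9.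

Third: step 8 (site selectivity of the allylic oxidation, C-10 against the C-15 methylene next to the exocyclic alkene). The fallback sets out from 12 and comes back at 13: γ-deprotonation with LiN(i-Pr)2/HMPA and α-selenenylation with PhSeBr give the α-phenylselanyl β,γ-unsaturated ester F5; H2O2/pyridine oxidises it to the selenoxide F6, which cannot undergo syn-elimination and rearranges by [2,3]-shift to the C-10 selenenate F7; hydrolysis gives the γ-hydroxy enoate F8, and MnO2 oxidises it to 13.

**Further compounds**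
F1 | step 2 | racemic 7a-allyl-6-methoxy-2,3,5,7a-tetrahydro-1H-inden-1-one | C=CCC12C=C(OC)CC=C1CCC2=O
F2 | step 5 | (3aS,7aS)-7a-(2-oxoethyl)hexahydro-1H-indene-1,6(2H)-dione | O=CC[C@]12CC(=O)CC[C@H]1CCC2=O
F3 | step 5 | (3aS,7aS)-7a-(prop-2-ynyl)hexahydro-1H-indene-1,6(2H)-dione | C#CC[C@]12CC(=O)CC[C@H]1CCC2=O
F4 | step 5 | 8-hydroxy-9-methylenetricyclo[6.2.1.0^{1,5}]undecan-2-one (13-OH analogue of 9) | C=C1C[C@]23C[C@@]1(O)CC[C@H]2CCC3=O
F5 | step 8 | 6-phenylselanyl Δ5(10)-7-oate (α-selenide of 12; C-6 configuration unassigned) | C=C1C[C@]23C[C@@]1(O[Si](CC)(CC)CC)CC[C@H]2C=CC3([Se]c4ccccc4)C(=O)OCC[Si](C)(C)C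
F6 | step 8 | selenoxide of F5 | C=C1C[C@]23C[C@@]1(O[Si](CC)(CC)CC)CC[C@H]2C=CC3([Se](=O)c4ccccc4)C(=O)OCC[Si](C)(C)C
F7 | step 8 | C-10 benzeneselenenate of the Δ5-7-oate | C=C1C[C@]23C[C@@]1(O[Si](CC)(CC)CC)CC[C@H]2C(O[Se]c4ccccc4)C=C3C(=O)OCC[Si](C)(C)C
F8 | step 8 | 10-hydroxy-Δ5-7-oate (C-10 epimers) | C=C1C[C@]23C[C@@]1(O[Si](CC)(CC)CC)CC[C@H]2C(O)C=C3C(=O)OCC[Si](C)(C)C
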